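The route rests on the dihydropyran ring fused to ring B: its benzylic CH2 sits ortho to the ring oxygen, so the O–C(CH3)2–CH2–CH2 unit is the retron of a hetero-Diels–Alder reaction between an o-quinone methide and isobutylene. The key step generates that o-quinone methide thermally from 5-bromo-2-hydroxybenzyl alcohol and traps it with isobutylene, closing the 2,2-dimethylchroman ring in one operation and leaving a bromine para to oxygen. The bromide becomes a boronic acid, which a 1,4-addition catalysed by [Rh(OH)(cod)]2 and an (S)-biaryl diphosphine joins to a 5-prenyloxychromone, setting (2S). A Claisen–Cope shift catalysed by Eu(fod)3 then moves the prenyl group to C8.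

Key step: step 1

Remark: the stereocentre is C2 of the flavanone and is (S) in the given structure. Positions are numbered as in chroman-4-one, and "prenyl" means 3-methylbut-2-enyl. Compounds 1, 2, 8 and 10 are taken as commercial.

Step 1
Reactants: 1 salicyl alcohol (5-bromo-2-hydroxybenzyl alcohol); 2 isobutylene (2-methylpropene)
Product: 4 aryl bromide 6-bromo-2,2-dimethylchroman, via o-quinone methide 3 (not isolated)
Conditions: 2 (about 20 equiv, condensed in), toluene, sealed steel autoclave, 180 °C
Reagents that add atoms: none
Why: Heating expels water from 1 (1,4-elimination across the phenol O–H and the benzylic C–OH) to give o-quinone methide 3, whose CH2=C–C=O unit is an electron-poor 1-oxadiene; isobutylene adds to it in an inverse-electron-demand hetero-Diels–Alder reaction that forms the benzylic CH2–CH2 bond and the O–C(CH3)2 bond in the same event, with rearomatization as driving force. The closest known reaction type is the thermal o-quinone methide/alkene cycloaddition used to make 2,2-dialkylchromans from salicyl alcohols or phenolic Mannich bases and 1,1-disubstituted alkenes. The dihydropyran ring is closed by a concerted but asynchronous [4+2] cycloaddition (four atoms from 3, two from the alkene), with C–C bond formation running ahead of C–O. No stereocentre is created. The step needs regioselectivity and chemoselectivity over self-condensation of 3: the polarization of both partners (nucleophilic CH2 terminus of isobutylene, electrophilic CH2 of 3, positive charge developing on the carbon that carries the two methyl groups and collapses onto oxygen) fixes the 2,2-dimethyl orientation, and the large excess of alkene with slow thermal release of 3 favours trapping over dimerization. The para bromine is inert here and, as a weak acceptor, makes 3 slightly more electrophilic.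

Step 2
Reactants: 4 aryl bromide 6-bromo-2,2-dimethylchroman
Product: 7 (2,2-dimethylchroman-6-yl)boronic acid, via aryllithium 5 (not isolated), via lithium triisopropoxyborate 6 (not isolated)
Conditions: n-BuLi, THF, −78 °C; B(OiPr)3, −78 °C to rt; 1 M aq. HCl
Reagents that add atoms: triisopropyl borate CC(C)OB(OC(C)C)OC(C)C; water O
Why: Bromine–lithium exchange on an electron-rich aryl bromide, trapping of the aryllithium by the borate and acidic hydrolysis of the ate complex is the standard boronic acid synthesis, and the chroman ether is inert to it.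

Step 3
Reactants: 8 5,7-dihydroxychromone
Product: 9 5-hydroxy-7-(triisopropylsilyloxy)chromen-4-one
Conditions: TIPSCl (1.05 equiv), imidazole, DMF, 0 °C to rt
Reagents that add atoms: triisopropylsilyl chloride CC(C)[Si](Cl)(C(C)C)C(C)C
Why: Selective silylation should occur at the more acidic, unhindered 7-OH, because the 5-OH is tied up in a hydrogen bond to the C4 carbonyl.

Step 4
Reactants: 9 5-hydroxy-7-(triisopropylsilyloxy)chromen-4-one; 10 prenyl alcohol (3-methylbut-2-en-1-ol)
Product: 11 5-(3-methylbut-2-enyloxy)-7-(triisopropylsilyloxy)chromen-4-one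
Conditions: PPh3, DIAD, THF, 0 °C to rt
Reagents that add atoms: none
Why: Mitsunobu etherification alkylates the chelated 5-OH under neutral conditions that leave the aryl silyl ether intact, as is established for 5-hydroxy flavonoids carrying a protected 7-OH.

Step 5
Reactants: 11 5-(3-methylbut-2-enyloxy)-7-(triisopropylsilyloxy)chromen-4-one; 7 (2,2-dimethylchroman-6-yl)boronic acid
Product: 12 (2S)-2-(2,2-dimethylchroman-6-yl)-5-(3-methylbut-2-enyloxy)-7-(triisopropylsilyloxy)chroman-4-one
Conditions: 7 (2.5 equiv), [Rh(OH)(cod)]2 (2 mol %), (S)-MeO-F12-BIPHEP (4.4 mol %), CH2Cl2/H2O (10:1), rt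
Reagents that add atoms: none
Why: Hayashi–Miyaura asymmetric 1,4-addition (aryl transfer from boron to monovalent rhodium, enantioface-selective insertion of the chromone C2=C3 bond, protonolysis of the rhodium enolate) with the electron-poor diphosphine (S)-2,2'-bis[bis(3,4,5-trifluorophenyl)phosphino]-6,6'-dimethoxy-1,1'-biphenyl, which is known to activate chromones at room temperature; the (S)-ligand is expected, by the model established for cyclic enones, to deliver the aryl group to the face that gives (2S), and the antipodal ligand is available should the sense prove opposite.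

Step 6
Reactants: 12 (2S)-2-(2,2-dimethylchroman-6-yl)-5-(3-methylbut-2-enyloxy)-7-(triisopropylsilyloxy)chroman-4-one
Product: 15 (2S)-2-(2,2-dimethylchroman-6-yl)-5-hydroxy-8-(3-methylbut-2-enyl)-7-(triisopropylsilyloxy)chroman-4-one, via Claisen dienone 13 (not isolated), via Cope dienone 14 (not isolated)
Conditions: Eu(fod)3 (10 mol %), CHCl3, 65 °C, sealed tube
Reagents that add atoms: none
Why: Eu(fod)3 chelates the C4 carbonyl and the C5 ether oxygen and catalyses an aromatic Claisen shift to C6 (the only free ortho position), after which the crowded 1,1-dimethylallyl dienone 13 undergoes a Cope shift to C8 and dienone 14 enolizes, so that this known para-Claisen–Cope sequence of 5-prenyloxy flavanones should deliver an unrearranged prenyl group at C8 without touching C2.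

Step 7
Reactants: 15 (2S)-2-(2,2-dimethylchroman-6-yl)-5-hydroxy-8-(3-methylbut-2-enyl)-7-(triisopropylsilyloxy)chroman-4-one
Product: 16 Euchrenone a16
Conditions: HF·pyridine, THF, 0 °C
Reagents that add atoms: none
Why: Fluoride-mediated cleavage of the aryl silyl ether under buffered, non-basic conditions should spare the prenyl group and avoid the base-induced ring opening to the chalcone that would racemize C2.

Compound list
1 | 5-bromo-2-hydroxybenzyl alcohol [4-bromo-2-(hydroxymethyl)phenol] | OCc1cc(Br)ccc1O | starting material
2 | isobutylene (2-methylpropene) | CC(C)=C | starting material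
3 | 4-bromo-6-methylidenecyclohexa-2,4-dien-1-one (o-quinone methide) | C=C1C=C(Br)C=CC1=O | intermediate
4 | 6-bromo-2,2-dimethylchroman (6-bromo-2,2-dimethyl-3,4-dihydro-2H-chromene) | CC1(C)CCc2cc(Br)ccc2O1 | intermediate
5 | (2,2-dimethylchroman-6-yl)lithium | [Li]c1ccc2OC(C)(C)CCc2c1 | intermediate
6 | lithium (2,2-dimethylchroman-6-yl)triisopropoxyborate | [Li+].CC(C)O[B-](OC(C)C)(OC(C)C)c1ccc2OC(C)(C)CCc2c1 | intermediate
7 | (2,2-dimethylchroman-6-yl)boronic acid | OB(O)c1ccc2OC(C)(C)CCc2c1 | intermediate
8 | 5,7-dihydroxychromone (5,7-dihydroxy-4H-chromen-4-one) | O=c1ccoc2cc(O)cc(O)c12 | starting material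
9 | 5-hydroxy-7-(triisopropylsilyloxy)chromen-4-one | CC(C)[Si](Oc1cc(O)c2c(c1)occc2=O)(C(C)C)C(C)C | intermediate
10 | prenyl alcohol (3-methylbut-2-en-1-ol) | CC(C)=CCO | starting material
11 | 5-(3-methylbut-2-enyloxy)-7-(triisopropylsilyloxy)chromen-4-one | CC(C)=CCOc1cc(O[Si](C(C)C)(C(C)C)C(C)C)cc2occc(=O)c12 | intermediate
12 | (2S)-2-(2,2-dimethylchroman-6-yl)-5-(3-methylbut-2-enyloxy)-7-(triisopropylsilyloxy)chroman-4-one | CC(C)=CCOc1cc(O[Si](C(C)C)(C(C)C)C(C)C)cc2c1C(=O)C[C@@H](c1ccc3c(c1)CCC(C)(C)O3)O2 | intermediate
13 | Claisen dienone: (2S)-2-(2,2-dimethylchroman-6-yl)-6-(2-methylbut-3-en-2-yl)-7-(triisopropylsilyloxy)-2,3-dihydrochromene-4,5(6H)-dione, C6 configuration undefined | C=CC(C)(C)C1C(=O)C2=C(C=C1O[Si](C(C)C)(C(C)C)C(C)C)O[C@H](c1ccc3c(c1)CCC(C)(C)O3)CC2=O | intermediate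
14 | Cope dienone: (2S)-2-(2,2-dimethylchroman-6-yl)-8-(3-methylbut-2-enyl)-7-(triisopropylsilyloxy)-2,3-dihydrochromene-4,5(8H)-dione, C8 configuration undefined | CC(C)=CCC1C(O[Si](C(C)C)(C(C)C)C(C)C)=CC(=O)C2=C1O[C@H](c1ccc3c(c1)CCC(C)(C)O3)CC2=O | intermediate
15 | (2S)-2-(2,2-dimethylchroman-6-yl)-5-hydroxy-8-(3-methylbut-2-enyl)-7-(triisopropylsilyloxy)chroman-4-one | CC(C)=CCc1c(O[Si](C(C)C)(C(C)C)C(C)C)cc(O)c2c1O[C@H](c1ccc3c(c1)CCC(C)(C)O3)CC2=O | intermediate
16 | Euchrenone a16, (2S)-2-(2,2-dimethylchroman-6-yl)-5,7-dihydroxy-8-(3-methylbut-2-enyl)chroman-4-one | CC(C)=CCc1c(O)cc(O)c2c1O[C@H](c1ccc3c(c1)CCC(C)(C)O3)CC2=O | target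

Total step count: 7
Longest linear sequence: 5 steps (8 → 9 → 11 → 12 → 15 → 16, steps 3 to 7; the branch 1 → 4 → 7 joins at step 5)

Steps most likely to fail

1. Step 1 (key step). The o-quinone methide may self-condense (dimers, trimers, benzyl ethers) faster than the unactivated alkene traps it. The fallback sets out from 1 and comes back at 4; it forms the same two bonds stepwise by an anionic route at low temperature. Compound 1 is carbonated selectively on the phenol (Boc2O, DIPEA, cat. DMAP, CH2Cl2, 0 °C) to tert-butyl 4-bromo-2-(hydroxymethyl)phenyl carbonate F1. Treatment with 2-methylallylmagnesium chloride (2.2 equiv, THF, −78 °C to rt) should deprotonate the benzylic alcohol, transfer the Boc group to it, eliminate to the same o-quinone methide and add the Grignard reagent 1,4, giving 4-bromo-2-(3-methylbut-3-en-1-yl)phenol F2. Markovnikov cycloetherification of the phenol onto the 1,1-disubstituted alkene (cat. TfOH or Amberlyst 15, CH2Cl2, 0 °C) then closes the ring to 4.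

2. Step 5. The electron-rich chromone may insert slowly, so that protodeboronation of the electron-rich boronic acid outruns addition, or the facial selectivity may be poor. The fallback sets out from 11 and 7 and comes back at 12; it replaces catalyst-controlled C–C formation by a racemic addition and a kinetic resolution. Addition of 7 to 11 under achiral cationic divalent palladium catalysis (Pd(OCOCF3)2, 2,2'-bipyridine, ClCH2CH2Cl/H2O, 60 °C) should give racemic 2-(2,2-dimethylchroman-6-yl)-5-(3-methylbut-2-enyloxy)-7-(triisopropylsilyloxy)chroman-4-one F3. Asymmetric transfer hydrogenation (Cp*RhCl[(R,R)-TsDPEN] cat., HCO2H/Et3N, EtOAc, rt, stopped near half conversion) is expected to reduce the (2R)-enantiomer to cis-(2R,4R)-2-(2,2-dimethylchroman-6-yl)-5-(3-methylbut-2-enyloxy)-7-(triisopropylsilyloxy)chroman-4-ol F4. Unreacted (2S)-ketone 12 is then separated from F4 by chromatography.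

3. Step 6. The Claisen dienone may enolize to the 6-(1,1-dimethylallyl) phenol before the Cope shift, the silyl ether may be lost, or Lewis-acid-induced opening of the pyranone ring may erode the C2 configuration. The fallback sets out from 11 and comes back at 15; it moves the rearrangement ahead of the stereocentre so that forcing conditions become admissible. Chromone 11 is rearranged (Eu(fod)3, PhCl, 80 °C, or N,N-diethylaniline, 200 °C) to 5-hydroxy-8-(3-methylbut-2-enyl)-7-(triisopropylsilyloxy)chromen-4-one F5. Addition of 7 to F5 under the conditions of step 5 (warmed if the chelating 5-hydroxy group slows the catalyst) should then give 15 directly.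

Further compounds
F1 | step 1 | tert-butyl 4-bromo-2-(hydroxymethyl)phenyl carbonate | CC(C)(C)OC(=O)Oc1ccc(Br)cc1CO
F2 | step 1 | 4-bromo-2-(3-methylbut-3-en-1-yl)phenol | C=C(C)CCc1cc(Br)ccc1O
F3 | step 5 | racemic 2-(2,2-dimethylchroman-6-yl)-5-(3-methylbut-2-enyloxy)-7-(triisopropylsilyloxy)chroman-4-one | CC(C)=CCOc1cc(O[Si](C(C)C)(C(C)C)C(C)C)cc2c1C(=O)CC(c1ccc3c(c1)CCC(C)(C)O3)O2
F4 | step 5 | (2R,4R)-2-(2,2-dimethylchroman-6-yl)-5-(3-methylbut-2-enyloxy)-7-(triisopropylsilyloxy)chroman-4-ol | CC(C)=CCOc1cc(O[Si](C(C)C)(C(C)C)C(C)C)cc2c1[C@H](O)C[C@H](c1ccc3c(c1)CCC(C)(C)O3)O2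
F5 | step 6 | 5-hydroxy-8-(3-methylbut-2-enyl)-7-(triisopropylsilyloxy)chromen-4-one | CC(C)=CCc1c(O[Si](C(C)C)(C(C)C)C(C)C)cc(O)c2c1occc2=O
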